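Numbering: ring C1, C5–C10; C1 bears OH and the chain C2(=O)–C3=C4–C15; C5 bears the angelate; lactone O–C6, C7–C11(=C13)–C12(=O); C9 bears OH; C10 bears C14.
Cuts: C9 carbinol from its ketone; the 5-O-angelate and the C2/C3=C4 enone from one oxan-4-one in which O-5 is bonded to C4; lactone C7–C11 and C11=C13 from a phosphonoacetate on O-6; C9–C10 and C1–C5 by an intramolecular de Mayo reaction; the tether from 2-diazocyclopentane-1,3-dione, (R)-propylene oxide and 2-oxobutanoic acid.
Enabling feature: the oxygenated C9 and C6 flank C10–C1–C5, so C9–C10–C1–C5–C6 is a 1,5-dicarbonyl (de Mayo) array and the cycloheptane is a cyclopentane-1,3-dione (C5, C6, C7, C8, C9) expanded by C10–C1; O-5 is δ to C4, so a temporary O5–C4 bond (ring O, C4, C3, C2, C1, C5) ties the alkene partner to C5.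
Forward ring order: cyclopentane (bought), then oxanone and cyclobutane (photocycloaddition), cycloheptane (retro-aldol of the old C5–C9 bond), γ-lactone, and last the oxanone is opened.
Stereochemistry: the only imported stereocentre is C4 from (R)-propylene oxide; it sets C1, then C5 and C10 on the cis-fused oxanone, and is erased when C3=C4 forms; C6 by chelation-controlled reduction then Mitsunobu inversion, C7 by the tethered Michael addition, C9 by hydroxyl-directed reduction.

Key step: step 6

Step 1
Reactants: 1 2-oxobutanoic acid
Product: 2 N-methoxy-N-methyl-2-oxobutanamide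
Conditions: MeNHOMe·HCl, EDC·HCl, N-methylmorpholine, CH2Cl2, 0 °C to rt
Reagents that add atoms: N,O-dimethylhydroxylamine hydrochloride, CNOC.Cl
Why: Carbodiimide amide coupling gives the Weinreb amide, which will accept one alkyllithium and stop at the ketone.

Step 2
Reactants: 2 N-methoxy-N-methyl-2-oxobutanamide
Product: 3 (Z)-2-(tert-butyldimethylsilyloxy)-N-methoxy-N-methylbut-2-enamide
Conditions: TBSOTf, Et3N, CH2Cl2, 0 °C
Reagents that add atoms: tert-butyldimethylsilyl triflate, CC(C)(C)[Si](C)(C)OS(=O)(=O)C(F)(F)F
Why: Soft enolisation and O-silylation of the α-keto amide, which can enolise only toward its CH2 group, should give the (Z)-silyl enol ether and so installs the C1 oxygen and the C1=C10 alkene.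

Step 3
Reactants: 4 (R)-2-methyloxirane; 3 (Z)-2-(tert-butyldimethylsilyloxy)-N-methoxy-N-methylbut-2-enamide
Product: 6 (2Z,6R)-3-(tert-butyldimethylsilyloxy)-6-hydroxyhept-2-en-4-one, via dilithiated (R)-propan-2-ol 5 (not isolated)
Conditions: lithium 4,4'-di-tert-butylbiphenylide (2.1 equiv), THF, −78 °C; then 3, −78 °C; aq. NH4Cl
Reagents that add atoms: none
Why: Reductive lithiation of the epoxide by an arene radical anion cleaves the CH2–O bond to the β-oxido primary alkyllithium, which the Weinreb amide acylates (ketone synthesis) without touching the carbinol stereocentre, the future C4.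

Step 4
Reactants: 7 cyclopentane-1,3-dione
Product: 8 2-diazocyclopentane-1,3-dione
Conditions: 4-acetamidobenzenesulfonyl azide, Et3N, MeCN, 0 °C to rt
Reagents that add atoms: 4-acetamidobenzenesulfonyl azide, CC(=O)Nc1ccc(cc1)S(=O)(=O)N=[N+]=[N-]
Why: Regitz diazo transfer to the acidic C2 of the 1,3-dione.

Step 5
Reactants: 8 2-diazocyclopentane-1,3-dione; 6 (2Z,6R)-3-(tert-butyldimethylsilyloxy)-6-hydroxyhept-2-en-4-one
Product: 9 3-hydroxy-2-{[(2R,5Z)-5-(tert-butyldimethylsilyloxy)-4-oxohept-5-en-2-yl]oxy}cyclopent-2-en-1-one
Conditions: Rh2(OAc)4 (1 mol %), PhCF3, 60 °C, slow addition of 8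
Reagents that add atoms: none
Why: Rhodium-carbenoid O–H insertion into the secondary alcohol gives the enolised 2-alkoxy-1,3-dione with retention at the carbinol carbon, and should outrun attack on the hindered, acyl-substituted enol ether.

Step 6
Reactants: 9 3-hydroxy-2-{[(2R,5Z)-5-(tert-butyldimethylsilyloxy)-4-oxohept-5-en-2-yl]oxy}cyclopent-2-en-1-one
Product: 11 triketone with ketones at C2, C6 and C9, O-5 bonded to C4 (cis-fused 2-methyloxan-4-one on the 10-methylcycloheptane-1,4-dione), OTBS at C1, with H-5, OTBS-1 and Me-10 on one face and C4 R, via cyclobutanol photoadduct 10 (not isolated)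
Conditions: hν (300–350 nm, Pyrex), degassed MeCN (5 mM), rt; then DBU (0.1 equiv), 0 °C
Reagents that add atoms: none
Why: The excited enolised 1,3-dione (a β-hydroxy enone) adds through its C5=C9 bond to the tethered enol-ether alkene C1=C10, the first bond C5–C1 closing the oxan-4-one ring 6-exo (the four-atom tether allows only this straight regiochemistry) and the second bond C9–C10 closing the cyclobutane by collapse of the 1,4-diradical, after which the strained cyclobutanol 10 undergoes retro-aldol cleavage of the old C5–C9 bond, so the seven-membered ring arises by two-carbon ring expansion and not by cyclisation. The closest known reaction type is the intramolecular de Mayo reaction of cyclic 1,3-diketone enols with tethered alkenes. C1 is set relative to C4 in the first bond formation, by chair-like closure with the C4 methyl and the bulky silyloxy group equatorial and the alkene carbon C10 axial, where it can reach C9. C5 is set when the enolate left by the fragmentation is protonated on the convex face, anti to the axial C10 and the seven-membered ring, giving the cis-fused oxanone, which is also the more stable epimer as long as the C4 methyl stays equatorial. C10 comes from an unselective radical recombination but lies α to the C9 ketone and should be equilibrated by DBU to the epimer with the methyl exo, cis to the silyloxy group. The step needs face selectivity on the planar enol and has only the tether stereocentre to supply it, while E/Z isomerisation of the enone is harmless because the alkene geometry is lost.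

Step 7
Reactants: 11 triketone
Product: 12 ene-dione (11 with a C7=C8 double bond between the C6 and C9 ketones)
Conditions: IBX, DMSO, 65 °C
Reagents that add atoms: none
Why: IBX dehydrogenation of a ketone to an enone; the C7–C8 CH2–CH2 unit lies between two carbonyl groups and should be desaturated before the singly activated CH2 of the oxanone.

Step 8
Reactants: 12 ene-dione
Product: 13 C6 allylic alcohol (6-hydroxy-7-en-9-one; OH cis to O-5, epimeric at C6 to the target)
Conditions: Zn(BH4)2, Et2O, −78 to −40 °C; aq. NH4Cl
Reagents that add atoms: none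
Why: Chelation-controlled 1,2-reduction, in which zinc bridges the C6 carbonyl and the adjacent ring ether oxygen, activating it over the hindered C9 and C2 ketones, and hydride enters on the side of H-5 (Cram chelate).

Step 9
Reactants: 13 C6 allylic alcohol
Product: 14 C6 diethylphosphonoacetate (ester oxygen trans to O-5, C6 as in the target)
Conditions: (EtO)2P(O)CH2CO2H, PPh3, DIAD, toluene, 0 °C to rt
Reagents that add atoms: diethylphosphonoacetic acid, CCOP(=O)(CC(=O)O)OCC
Why: Mitsunobu esterification inverts the allylic C6 carbinol by SN2 displacement and places the ester on the face of the future lactone.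

Step 10
Reactants: 14 C6 diethylphosphonoacetate
Product: 16 α-methylene 12,6-lactone (cis-fused at C6–C7) with the C9 ketone, the C4–O–C5 oxanone and OTBS at C1, via α-phosphono lactone 15 (not isolated)
Conditions: KOtBu (1.05 equiv), THF, −78 to 0 °C; then (CH2O)n, 0 °C to rt; aq. NH4Cl
Reagents that add atoms: paraformaldehyde (as formaldehyde), C=O
Why: Tandem intramolecular Michael addition and Horner–Wadsworth–Emmons olefination, in which the phosphonate carbanion tethered on O-6 adds 5-exo to C7 of the C9 enone from the face of the tether (cis lactone, sets C7) and the α-phosphono lactone anion then olefinates formaldehyde.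

Step 11
Reactants: 16 α-methylene lactone oxanone
Product: 18 5-O-angeloyl-1-O-TBS 9-ketone (the target with OTBS at C1 and C=O at C9), via lithium C5-alkoxide 17 (not isolated)
Conditions: LiN(SiMe3)2 (1.1 equiv), THF, −78 to −30 °C; then angelic anhydride, −78 to 0 °C; aq. NH4Cl
Reagents that add atoms: angelic anhydride, C/C=C(/C)C(=O)OC(=O)/C(C)=C\C
Why: E1cB retro-oxa-Michael opening of the oxanone enolate (enolisation by the amide base is reversible and only this enolate can expel a β-alkoxide) gives the (E)-crotonoyl ketone and the C5 lithium alkoxide, which cannot reach the trans-disposed lactone and is acylated by the anhydride without Z to E isomerisation.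

Step 12
Reactants: 18 5-O-angeloyl-1-O-TBS 9-ketone
Product: 19 9-ketone with free C1 hydroxyl (the target oxidised at C9)
Conditions: HF·pyridine, THF, 0 °C to rt
Reagents that add atoms: none
Why: Fluoride cleavage of the tertiary silyl ether under non-basic conditions that should spare the angelate, both enones and the β-hydroxy ketone.

Step 13
Reactants: 19 9-ketone
Product: 20 target
Conditions: Me4NBH(OAc)3, MeCN/AcOH (1:1), −30 °C
Reagents that add atoms: none
Why: Evans–Saksena hydroxyl-directed reduction, in which the C1 hydroxyl binds boron and delivers hydride through a six-membered transition state to the same face of the C9 ketone (1,3-anti diol), while the hindered conjugated C2 ketone, the lactone and the ester should not react.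

Compound list
1 | 2-oxobutanoic acid | CCC(=O)C(=O)O | starting material
2 | N-methoxy-N-methyl-2-oxobutanamide | CCC(=O)C(=O)N(C)OC | intermediate
3 | (Z)-2-(tert-butyldimethylsilyloxy)-N-methoxy-N-methylbut-2-enamide | C/C=C(\O[Si](C)(C)C(C)(C)C)C(=O)N(C)OC | intermediate
4 | (R)-2-methyloxirane | C[C@@H]1CO1 | starting material
5 | dilithiated (R)-propan-2-ol (lithium (R)-1-lithiopropan-2-olate) | [Li]C[C@@H](C)O[Li] | intermediate
6 | (2Z,6R)-3-(tert-butyldimethylsilyloxy)-6-hydroxyhept-2-en-4-one | C/C=C(\O[Si](C)(C)C(C)(C)C)C(=O)C[C@@H](C)O | intermediate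
7 | cyclopentane-1,3-dione | O=C1CCC(=O)C1 | starting material
8 | 2-diazocyclopentane-1,3-dione | O=C1CCC(=O)C1=[N+]=[N-] | intermediate
9 | 3-hydroxy-2-{[(2R,5Z)-5-(tert-butyldimethylsilyloxy)-4-oxohept-5-en-2-yl]oxy}cyclopent-2-en-1-one | O=C1CCC(O)=C1O[C@H](C)CC(=O)/C(O[Si](C)(C)C(C)(C)C)=C/C | intermediate
10 | cyclobutanol photoadduct (cyclopentanone, cyclobutanol and 2-methyloxan-4-one fused; C5–C9 bond still present; OH at C9, OTBS at C1) | O=C1CC[C@]2(O)[C@H](C)[C@@]3(O[Si](C)(C)C(C)(C)C)C(=O)C[C@@H](C)O[C@@]123 | intermediate
11 | triketone (ketones at C2, C6, C9; O-5 bonded to C4 as a cis-fused 2-methyloxan-4-one; OTBS at C1; H-5, OTBS-1, Me-10 on one face; C4 R) | O=C1CCC(=O)[C@H](C)[C@@]2(O[Si](C)(C)C(C)(C)C)C(=O)C[C@@H](C)O[C@@H]12 | intermediate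
12 | ene-dione (11 with C7=C8) | O=C1C=CC(=O)[C@H](C)[C@@]2(O[Si](C)(C)C(C)(C)C)C(=O)C[C@@H](C)O[C@@H]12 | intermediate
13 | C6 allylic alcohol (6-hydroxy-7-en-9-one, OH cis to O-5) | O[C@H]1C=CC(=O)[C@H](C)[C@@]2(O[Si](C)(C)C(C)(C)C)C(=O)C[C@@H](C)O[C@@H]12 | intermediate
14 | C6 diethylphosphonoacetate (ester oxygen trans to O-5) | CCOP(=O)(OCC)CC(=O)O[C@@H]1C=CC(=O)[C@H](C)[C@@]2(O[Si](C)(C)C(C)(C)C)C(=O)C[C@@H](C)O[C@@H]12 | intermediate
15 | α-phosphono 12,6-lactone (cis-fused; mixture at C11) | CCOP(=O)(OCC)C1C(=O)O[C@@H]2[C@H]1CC(=O)[C@H](C)[C@@]3(O[Si](C)(C)C(C)(C)C)C(=O)C[C@@H](C)O[C@@H]23 | intermediate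
16 | α-methylene 12,6-lactone with C9 ketone, C4–O–C5 oxanone and OTBS at C1 | C=C1C(=O)O[C@@H]2[C@H]1CC(=O)[C@H](C)[C@@]3(O[Si](C)(C)C(C)(C)C)C(=O)C[C@@H](C)O[C@@H]23 | intermediate
17 | lithium C5-alkoxide of the ring-opened (E)-crotonoyl 9-ketone | C=C1C(=O)O[C@@H]2[C@H]1CC(=O)[C@H](C)[C@@](O[Si](C)(C)C(C)(C)C)(C(=O)/C=C/C)[C@H]2O[Li] | intermediate
18 | 5-O-angeloyl-1-O-TBS 9-ketone | C=C1C(=O)O[C@@H]2[C@H]1CC(=O)[C@H](C)[C@@](O[Si](C)(C)C(C)(C)C)(C(=O)/C=C/C)[C@H]2OC(=O)/C(C)=C\C | intermediate
19 | 9-ketone with free C1 hydroxyl | C=C1C(=O)O[C@@H]2[C@H]1CC(=O)[C@H](C)[C@@](O)(C(=O)/C=C/C)[C@H]2OC(=O)/C(C)=C\C | intermediate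
20 | CNP0149130.1 | C=C1C(=O)O[C@@H]2[C@H]1C[C@@H](O)[C@H](C)[C@@](O)(C(=O)/C=C/C)[C@H]2OC(=O)/C(C)=C\C | target

Total steps: 13. Longest linear sequence: 12 (steps 1–3 and 5–13).

Steps most likely to fail

Step 6. The tether may close through the other chair, so that the enone adds to the opposite face of the enol and the C1-epimeric series forms. The triketone may also undergo secondary photoreactions (Norrish cleavage) on over-irradiation. Long exposure to base may open the oxanone by retro-oxa-Michael reaction and scramble C4 and C5. The fallback separates cycloaddition from fragmentation and sets out from 9. Acetylation (Ac2O, Et3N, DMAP) should give the enol acetate F1. Irradiation at 350 nm should give the cyclobutyl acetate photoadduct F2, which is isolable, no longer fragments in the light, and allows the diastereomers to be separated on the rigid tricycle. K2CO3 in MeOH at 0 °C then removes the acetate and triggers the retro-aldol cleavage, returning to the route at 11.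

Step 11. The base may enolise the C9 ketone at C8 or C10 instead, leading to aldol closure onto C2 or to O-acylation. It may also deprotonate the methylene lactone at C7, and the alkoxide may re-close by oxa-Michael addition before it is acylated. The fallback avoids enolates and sets out from 16. Sc(OTf)3 (5 mol %) with angelic anhydride in MeCN at −20 °C should open the oxanone reversibly through its enol and acylate the free C5 hydroxyl in situ, both known Lewis-acid-catalysed processes. This returns directly to 18 and makes no new compound (F0).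

Step 13. Hydride may also be delivered from the boron-bound C1 oxygen to the C2 enone carbonyl, giving partial over-reduction. The fallback accepts this and sets out from 19. Excess Me4NBH(OAc)3 at 0 °C should reduce both ketones to the C2 allylic alcohol F3, with C9 still set by the directed delivery. MnO2 in CH2Cl2 then re-oxidises only the allylic C2 carbinol and returns to the route at 20.

Further compounds
F1 | step 6 | enol acetate of 9, 3-acetoxy-2-{[(2R,5Z)-5-(tert-butyldimethylsilyloxy)-4-oxohept-5-en-2-yl]oxy}cyclopent-2-en-1-one | CC(=O)OC1=C(O[C@H](C)CC(=O)/C(O[Si](C)(C)C(C)(C)C)=C/C)C(=O)CC1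
F2 | step 6 | cyclobutyl acetate photoadduct (C9 acetate of 10) | O=C1CC[C@]2(OC(C)=O)[C@H](C)[C@@]3(O[Si](C)(C)C(C)(C)C)C(=O)C[C@@H](C)O[C@@]123
F0 | step 11 | none | none
F3 | step 13 | C2 allylic alcohol of the target (mixture at C2) | C=C1C(=O)O[C@@H]2[C@H]1C[C@@H](O)[C@H](C)[C@@](O)(C(O)/C=C/C)[C@H]2OC(=O)/C(C)=C\C
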